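1. Feature: the cyclohexane ring C1–C6, with the quaternary carbinol C1 (OH and CO2H) and oxygen on C3, C4 and C5, is a 3-deoxyhept-2-ulosonate chain folded so that its C7 is bonded to its C2; that bond is C1–C2 of the target.
2. Target 13 ⇒ triallyl compound 12 (one allyl ester, two aryl allyl ethers, removed together) ⇒ C3 ketone 10 (hydride to C3 from the equatorial side gives the axial 3-OH).
3. 10 ⇒ allyl 3-dehydroquinate 5 + two acid chlorides 9 (from p-coumaric acid 6); the C4–O and C5–O esters are made while C3 is a carbonyl.
4. 5 ⇒ 3-dehydroquinic acid 4 ⇒ heptulosonate phosphate 3; the enzymatic aldol closes the cyclohexane, the only ring formed in the route.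
5. 3 ⇒ D-erythrose 4-phosphate 1 + phosphoenolpyruvate 2 (enzymatic aldol). Target C4 comes from 1, C5 is set in step 1, C1 in step 2, C3 in step 7.

Key step: step 2

Assumption: 1–4 are drawn as free acids although they are handled as salts near pH 7; recombinant E. coli DAHP synthase (AroG) and 3-dehydroquinate synthase (AroB) are used as isolated enzymes, and species that never leave an active site are not counted as compounds.
Remark: ring positions follow quinic acid numbering (C1 carboxyl-bearing carbinol; C3 ketone or axial hydroxyl; C4 and C5 the trans pair of oxygens).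

Step 1
Reactants: 1 D-erythrose 4-phosphate; 2 phosphoenolpyruvic acid
Product: 3 3-deoxy-D-arabino-hept-2-ulosonic acid 7-phosphate (DAHP)
Conditions: DAHP synthase (E. coli AroG), MnCl2 (cat.), HEPES buffer pH 7.0, 25 °C; anion exchange (Et3NH·HCO3 gradient)
Reagents that add atoms: water, O
Why: In this enzymatic aldol-type addition C3 of the enol phosphate 2 adds to the re face of the aldehyde of 1 while water attacks C2 of 2 with C–O cleavage of the phosphate, so the enzyme sets the new C4 centre (R) and C5 and C6 come unchanged from 1.

Step 2
Reactants: 3 DAHP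
Product: 4 3-dehydroquinic acid
Conditions: 3-dehydroquinate synthase (E. coli AroB), NAD+ (cat.), CoCl2 (cat.), MOPS buffer pH 7.5, 25 °C; AG 1-X8 (acetate form), aq AcOH gradient; freeze-dry
Reagents that add atoms: none
Why: The closest known reaction type is an intramolecular aldol addition of a ketone enol to an α-keto acid, here the native reaction of the enzyme: bound NAD+ oxidises the C5 hydroxyl of 3 (heptulosonate numbering), the acidified H6 is removed and phosphate leaves C7 by E1cB elimination, and the bound NADH returns hydride to C5 with the original configuration. Opening of the hemiketal of the resulting enol ether frees the C6=C7 enol and the C2 keto acid, and C7 adds to C2, which makes the C1–C2 bond of the target numbering. This closes the single carbocycle, the cyclohexane, in a 6-(enolendo)-exo-trig mode. The only new stereocentre, the C1 carbinol, is controlled by the chair-like folding held by the active site, in which the oxygens on C4 and C5 and the carboxylate are equatorial and the new hydroxyl is axial. The step needs one regiochemistry of enol formation and a product that survives without dehydration: the C7 phosphate secures the first, because its elimination is the only route to an enol and places it at C6=C7, and pH 7.5 at 25 °C secures the second. The carbinol centres at C4 and C5 are not touched, and because C3 emerges as a carbonyl it has no hydroxyl to esterify in step 6.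

Step 3
Reactants: 4 3-dehydroquinic acid
Product: 5 allyl 3-dehydroquinate
Conditions: CsHCO3 (1.05 equiv), allyl bromide (1.5 equiv), DMF, 0 °C → rt
Reagents that add atoms: allyl bromide, C=CCBr
Why: SN2 O-alkylation of the caesium carboxylate should give the ester because the carboxylate is the only group ionised by hydrogen carbonate, so the hydroxyls stay unalkylated, the β-hydroxy ketone meets no base able to dehydrate it, and no stereocentre is touched.

Step 4
Reactants: 6 p-coumaric acid
Product: 8 (E)-4-(allyloxy)cinnamic acid, via allyl (E)-4-(allyloxy)cinnamate 7 (not isolated)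
Conditions: allyl bromide (2.5 equiv), K2CO3 (3 equiv), DMF, rt; then NaOH, MeOH/H2O, 50 °C; HCl
Reagents that add atoms: allyl bromide, C=CCBr
Why: Williamson O-allylation of phenoxide and carboxylate is followed by saponification, in which hydroxide cleaves only the allyl ester because the aryl allyl ether has no acyl carbon, and the E alkene is unchanged.

Step 5
Reactants: 8 (E)-4-(allyloxy)cinnamic acid
Product: 9 (E)-4-(allyloxy)cinnamoyl chloride
Conditions: (COCl)2, DMF (cat.), CH2Cl2, 0 °C → rt; evaporate, use crude
Reagents that add atoms: oxalyl chloride, O=C(Cl)C(=O)Cl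
Why: DMF-catalysed chlorination of a carboxylic acid with oxalyl chloride is standard for cinnamic acids and leaves the aryl allyl ether and the E alkene untouched.

Step 6
Reactants: 5 allyl 3-dehydroquinate; 9 (E)-4-(allyloxy)cinnamoyl chloride (2.5 equiv)
Product: 10 allyl 4,5-bis-O-[(E)-4-(allyloxy)cinnamoyl]-3-dehydroquinate
Conditions: pyridine (6 equiv), CH2Cl2, −20 → 0 °C, no DMAP
Reagents that add atoms: none
Why: Pyridine-mediated O-acylation with an acyl chloride should esterify the two equatorial secondary hydroxyls and leave the hindered axial tertiary C1 hydroxyl free, the weak base, low temperature and absence of DMAP being chosen to hold back enolisation toward C4 and E1cB loss of the C5 carboxylate; no stereocentre is formed.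

Step 7
Reactants: 10 allyl 4,5-bis-O-[(E)-4-(allyloxy)cinnamoyl]-3-dehydroquinate
Product: 12 allyl 4,5-bis-O-[(E)-4-(allyloxy)cinnamoyl]quinate, via C1-O-diethylboryl ketone 11 (not isolated)
Conditions: Et2BOMe (1.2 equiv), THF/MeOH 4:1, −78 °C; NaBH4 (1.5 equiv), −78 °C; AcOH, −78 °C → rt; MeOH co-evaporation
Reagents that add atoms: methoxydiethylborane, CCB(CC)OC (its BEt2 group is held in 11 only and is gone from 12)
Why: In this Narasaka–Prasad 1,3-syn reduction the axial C1 hydroxyl is converted to the borinate 11, whose boron sits over the axial face of the C3 carbonyl and can bind its oxygen, so borohydride should add from the equatorial side and set the C3 hydroxyl axial, cis to O1 and O4 as in quinic acid, while the new oxygen stays on boron until the acidic quench so that the C4 acyl group does not shift and the esters, enoates and allyl ethers are inert to NaBH4 at −78 °C.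

Step 8
Reactants: 12 allyl 4,5-bis-O-[(E)-4-(allyloxy)cinnamoyl]quinate
Product: 13 target
Conditions: Pd(PPh3)4 (5 mol %), 4-MeC6H4SO2H (3.6 equiv), THF/MeOH, rt
Reagents that add atoms: none
Why: In this Tsuji–Trost-type deallylation zerovalent palladium ionises the allyl ester and both aryl allyl ethers and the sulfinate takes up each allyl group as a sulfone, while the acidic scavenger keeps the acid and phenols protonated so that the cinnamate esters neither cleave nor migrate from O4 to O3 and no stereocentre is touched.

Compound list
1 | D-erythrose 4-phosphate, (2R,3R) | O=C[C@H](O)[C@H](O)COP(=O)(O)O | starting material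
2 | phosphoenolpyruvic acid (used as its potassium salt) | C=C(OP(=O)(O)O)C(=O)O | starting material
3 | 3-deoxy-D-arabino-hept-2-ulosonic acid 7-phosphate (DAHP), (4R,5S,6R), open-chain form drawn | OC(=O)C(=O)C[C@@H](O)[C@H](O)[C@H](O)COP(=O)(O)O | intermediate
4 | 3-dehydroquinic acid, (1R,3R,4S)-1,3,4-trihydroxy-5-oxocyclohexane-1-carboxylic acid; 1-OH cis to 4-OH, 4-OH and 5-OH trans | O[C@@H]1C(=O)C[C@@](O)(C(=O)O)C[C@H]1O | intermediate
5 | allyl 3-dehydroquinate (allyl ester of 4, same configuration) | O[C@@H]1C(=O)C[C@@](O)(C(=O)OCC=C)C[C@H]1O | intermediate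
6 | p-coumaric acid, (E)-4-hydroxycinnamic acid | O=C(O)/C=C/c1ccc(O)cc1 | starting material
7 | allyl (E)-4-(allyloxy)cinnamate | C=CCOC(=O)/C=C/c1ccc(OCC=C)cc1 | intermediate
8 | (E)-4-(allyloxy)cinnamic acid | O=C(O)/C=C/c1ccc(OCC=C)cc1 | intermediate
9 | (E)-4-(allyloxy)cinnamoyl chloride | O=C(Cl)/C=C/c1ccc(OCC=C)cc1 | intermediate
10 | allyl 4,5-bis-O-[(E)-4-(allyloxy)cinnamoyl]-3-dehydroquinate (configuration of 4) | O=C(/C=C/c1ccc(OCC=C)cc1)O[C@@H]1C(=O)C[C@@](O)(C(=O)OCC=C)C[C@H]1OC(=O)/C=C/c1ccc(OCC=C)cc1 | intermediate
11 | allyl 4,5-bis-O-[(E)-4-(allyloxy)cinnamoyl]-1-O-(diethylboryl)-3-dehydroquinate | O=C(/C=C/c1ccc(OCC=C)cc1)O[C@@H]1C(=O)C[C@@](OB(CC)CC)(C(=O)OCC=C)C[C@H]1OC(=O)/C=C/c1ccc(OCC=C)cc1 | intermediate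
12 | allyl 4,5-bis-O-[(E)-4-(allyloxy)cinnamoyl]quinate (1-OH, 3-OH and 4-O cis; 5-O trans to 4-O) | O=C(/C=C/c1ccc(OCC=C)cc1)O[C@@H]1[C@H](O)C[C@@](O)(C(=O)OCC=C)C[C@H]1OC(=O)/C=C/c1ccc(OCC=C)cc1 | intermediate
13 | target, (1S,3R,4R,5R) | O=C(/C=C/c1ccc(O)cc1)O[C@@H]1[C@H](O)C[C@@](O)(C(=O)O)C[C@H]1OC(=O)/C=C/c1ccc(O)cc1 | target

Total step count: 8
Longest linear sequence: 6 steps (steps 1, 2, 3, 6, 7, 8)

Steps most likely to fail

Step 6. The risk is base-triggered enolisation of the α-acyloxy ketone toward C4, followed by E1cB loss of the C5 carboxylate and onward aromatisation, or a ketol shift of the C4 hydroxy ketone before it is acylated. The fallback sets out from 5 and 8 and returns at 10. Acid 8 is condensed with DCC (0.5 equiv, CH2Cl2, 0 °C) to (E)-4-(allyloxy)cinnamic anhydride F1. Compound 5 is then acylated with F1 under Sc(OTf)3 catalysis in MeCN at −20 °C, an acid-catalysed esterification in which no base is present to form the enolate. Stopping at the diester stage should leave the tertiary hydroxyl free and give 10.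

Step 7. The risk is poor facial selectivity, that is hydride delivery from the axial face to give the C3 epimer, together with a shift of the C4 acyl group to O3 if the alkoxide is set free. The fallback sets out from 10 and returns at 12. The C1 hydroxyl is silylated with N,O-bis(trimethylsilyl)acetamide in MeCN at rt to allyl 4,5-bis-O-[(E)-4-(allyloxy)cinnamoyl]-1-O-(trimethylsilyl)-3-dehydroquinate F2, whose axial silyl ether blocks the axial face and removes the free hydroxyl. LiBH(s-Bu)3 (1.05 equiv) in THF at −78 °C, quenched with AcOH at that temperature, should then add hydride from the equatorial side to give allyl 4,5-bis-O-[(E)-4-(allyloxy)cinnamoyl]-1-O-(trimethylsilyl)quinate F3. Citric acid in MeOH at 0 °C removes the silyl ether to give 12.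

Step 3. The risk is dehydration of the β-hydroxy ketone to the dehydroshikimate ester and aromatisation while the carboxylate is formed and alkylated, or incomplete alkylation of a poorly soluble salt. The fallback sets out from 4 and returns at 5. O-allyl-N,N'-diisopropylisourea F4 is prepared from allyl alcohol and N,N'-diisopropylcarbodiimide with CuCl (cat.). The free acid 4 is esterified with F4 in THF/DMF at rt: the acid protonates the isourea and its carboxylate takes the allyl group, so no salt and no base are needed, and 5 results beside N,N'-diisopropylurea.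

Further compounds
F1 | step 6 | (E)-4-(allyloxy)cinnamic anhydride | C=CCOc1ccc(/C=C/C(=O)OC(=O)/C=C/c2ccc(OCC=C)cc2)cc1
F2 | step 7 | allyl 4,5-bis-O-[(E)-4-(allyloxy)cinnamoyl]-1-O-(trimethylsilyl)-3-dehydroquinate | O=C(/C=C/c1ccc(OCC=C)cc1)O[C@@H]1C(=O)C[C@@](O[Si](C)(C)C)(C(=O)OCC=C)C[C@H]1OC(=O)/C=C/c1ccc(OCC=C)cc1
F3 | step 7 | allyl 4,5-bis-O-[(E)-4-(allyloxy)cinnamoyl]-1-O-(trimethylsilyl)quinate | O=C(/C=C/c1ccc(OCC=C)cc1)O[C@@H]1[C@H](O)C[C@@](O[Si](C)(C)C)(C(=O)OCC=C)C[C@H]1OC(=O)/C=C/c1ccc(OCC=C)cc1
F4 | step 3 | O-allyl-N,N'-diisopropylisourea | C=CCOC(=NC(C)C)NC(C)C
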